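**Plan**
- Retrosynthesis: the two bonds to the carbonyl carbon C‑3 of the methylenecyclopentenone (C‑2–C‑3 and C‑3–C‑4) are cut first, removing CO and leaving a C‑2 enol triflate on the spiro‑cyclohexene and a vinyl group (C‑4=C‑15) on C‑5; then C‑2–C‑4' and C‑14–C‑15' of the spiro ring are cut (Diels–Alder).
- Enabling feature: C‑3 lies between the ring‑fusion alkene carbon C‑2 (shared by the five‑ and six‑membered rings) and the exo‑methylene carbon C‑4 on the C‑5 methine of the seven‑membered ring, so the ring is a 1,4‑diene plus one CO.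
- Forward: dehydrocostus lactone supplies both halves. The dienophile half 12 keeps its rings; in the diene half 9 the cyclopentane is excised (C‑3 leaves as CO2, C‑2 becomes a silyl dienol ether carbon, C‑4=C‑15 a vinyl group).
- Ring order: lactone and seven‑membered rings from the pool, then the spiro‑cyclohexene (step 12), then the cyclopentenone last (step 15).
- Stereochemistry: C‑5, C‑6, C‑7, C‑1', C‑5', C‑6', C‑7' from the pool; C‑11 (S) by thermodynamic and C‑11' (R) by kinetic enolate protonation; C‑4' by α‑face cycloaddition; C‑10 by ligand‑controlled copper hydride delivery.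

Key step: step 15

Remark: guaiane numbering is used for both halves, with primes for the half that carries the spiro centre C‑4'. Centres that are erased later (C‑4 of 5–7, C‑2 of 6, 13 and 14) are expected as mixtures and are left undefined in the SMILES; the C‑3 carbinol of 3 and 11 is drawn as the expected 3α epimer.

**Route**

Step 1
Reactants: 1 dehydrocostus lactone
Product: 2 mokko lactone, the (11S)‑11,13‑dihydro compound
Conditions: NaBH4, MeOH, 0 °C
Reagents that add atoms: none
Why: Conjugate hydride reduction of the α‑methylene‑γ‑lactone, the only electron‑poor alkene, followed by protonation of the lactone enolate under equilibrating conditions in methanol, should give the more stable 11S epimer (methyl α, on the face of H‑7 and away from C‑8).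

Step 2
Reactants: 2 mokko lactone
Product: 3 (11S)‑3α‑hydroxyguaia‑4(15),10(14)‑dien‑12,6α‑olide
Conditions: SeO2 (0.3 equiv), t‑BuOOH, CH2Cl2, rt
Reagents that add atoms: tert‑butyl hydroperoxide, CC(C)(C)OO
Why: Selenium dioxide allylic hydroxylation (ene reaction, then 2,3‑sigmatropic shift) at the cyclopentane methylene C‑3 next to the C‑4 exo‑methylene, as is usual for this lactone skeleton, with attack on the convex α face so that the 3α alcohol is expected; this centre is removed in step 3.

Step 3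
Reactants: 3 the 3α‑alcohol
Product: 4 (11S)‑3‑oxoguaia‑4(15),10(14)‑dien‑12,6α‑olide
Conditions: DMP, CH2Cl2, 0 °C to rt
Reagents that add atoms: none
Why: Dess–Martin oxidation of the secondary allylic alcohol to the exo‑methylene cyclopentanone under neutral conditions that leave the lactone and both exo‑methylenes untouched; no stereocentre is formed.

Step 4
Reactants: 4 the exo‑methylene ketone
Product: 5 (11S)‑15‑(dimethylphenylsilyl)‑3‑oxoguai‑10(14)‑en‑12,6α‑olide (C‑4 epimers)
Conditions: PhMe2Si–Bpin, CuSO4 (1 mol %), 4‑picoline (5 mol %), THF–H2O, rt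
Reagents that add atoms: (dimethylphenylsilyl)boronic acid pinacol ester, C[Si](C)(c1ccccc1)B1OC(C)(C)C(C)(C)O1
Why: Copper‑catalysed conjugate silyl transfer from the silylboronate to the only Michael acceptor places silicon β to C‑3 for the later regiospecific alkene formation; C‑4 forms as an epimer mixture that is erased in step 7.

Step 5
Reactants: 5 the β‑silyl ketone
Product: 6 (11S)‑15‑(dimethylphenylsilyl)‑2‑hydroxy‑3‑oxoguai‑10(14)‑en‑12,6α‑olide (C‑2 and C‑4 epimers)
Conditions: LiHMDS, THF, −78 °C; 2‑(phenylsulfonyl)‑3‑phenyloxaziridine; NH4Cl (aq)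
Reagents that add atoms: 2‑(phenylsulfonyl)‑3‑phenyloxaziridine, O=S(=O)(c1ccccc1)N1OC1c1ccccc1
Why: Kinetic deprotonation at the unhindered C‑2 methylene (the ketone α‑hydrogens are more acidic than the lactone α‑hydrogen, and C‑4 is tertiary and hindered) and electrophilic enolate hydroxylation by the N‑sulfonyloxaziridine give the α‑ketol; the carbinol configuration is irrelevant.

Step 6
Reactants: 6 the α‑ketol
Product: 7 (11S)‑15‑(dimethylphenylsilyl)‑2‑oxo‑2,3‑secoguai‑10(14)‑en‑12,6α‑olid‑3‑oic acid (C‑4 epimers)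
Conditions: NaIO4, THF–pH 7 buffer, rt
Reagents that add atoms: sodium periodate, [Na+].[O-]I(=O)(=O)=O
Why: Periodate cleavage of the α‑ketol cuts the C‑2–C‑3 bond, making C‑2 the aldehyde on C‑1 and C‑3 a carboxylic acid β to silicon; no new stereocentre is formed.

Step 7
Reactants: 7 the β‑silyl acid aldehyde
Product: 8 (11S)‑2‑oxo‑3‑nor‑2,3‑secoguaia‑4(15),10(14)‑dien‑12,6α‑olide (C‑1 formyl, C‑5 vinyl)
Conditions: graphite anode, Pt cathode, undivided cell, constant current (2.5 F/mol), Et3N (0.2 equiv), MeOH, 10 °C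
Reagents that add atoms: none
Why: Non‑Kolbe (Hofer–Moest) anodic decarboxylation gives a β‑silyl‑stabilised cation at C‑4 that loses silicon to methanol, so the C‑4=C‑15 vinyl group forms regiospecifically and C‑3 leaves as CO2 (the known anodic decarboxylation–desilylation of β‑silyl acids); the C‑4 stereocentre disappears.

Step 8
Reactants: 8 the vinyl aldehyde
Product: 9 (1E,11S)‑2‑(tert‑butyldimethylsilyloxy)‑3‑nor‑2,3‑secoguaia‑1,4(15),10(14)‑trien‑12,6α‑olide
Conditions: TBSOTf, Et3N, CH2Cl2, −78 to 0 °C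
Reagents that add atoms: tert‑butyldimethylsilyl trifluoromethanesulfonate, CC(C)(C)[Si](C)(C)OS(=O)(=O)C(F)(F)F
Why: Soft enolisation of the α‑branched β,γ‑unsaturated aldehyde removes H‑1 and gives the conjugated 1‑silyloxy‑1,3‑diene held s‑cis by the ring; the (E) geometry, with the silyloxy group turned away from the C‑14 methylene, is expected because it avoids the clash inside the diene, and C‑1 ceases to be a stereocentre.

Step 9
Reactants: 2 mokko lactone
Product: 10 11‑epi‑mokko lactone, the (11R) epimer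
Conditions: LDA, THF, −78 °C; then 2,6‑di‑tert‑butyl‑4‑methylphenol, −78 °C; NH4Cl (aq)
Reagents that add atoms: none
Why: Irreversible enolisation of the lactone and kinetic protonation of the planar enolate by a bulky phenol from the less hindered face (that of H‑7, anti to C‑8) should place the methyl group β (11R), the less stable epimer needed in the second half.

Step 10
Reactants: 10 11‑epi‑mokko lactone
Product: 11 (11R)‑3α‑hydroxyguaia‑4(15),10(14)‑dien‑12,6α‑olide
Conditions: SeO2 (0.3 equiv), t‑BuOOH, CH2Cl2, rt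
Reagents that add atoms: tert‑butyl hydroperoxide, CC(C)(C)OO
Why: The same selenium dioxide allylic hydroxylation at C‑3 as in step 2; the neutral conditions do not touch the kinetically set C‑11 centre, and the new carbinol is removed in step 11.

Step 11
Reactants: 11 the 3α‑alcohol
Product: 12 (11R)‑3‑oxoguaia‑4(15),10(14)‑dien‑12,6α‑olide
Conditions: DMP, CH2Cl2, 0 °C to rt
Reagents that add atoms: none
Why: Dess–Martin oxidation to the exo‑methylene cyclopentanone dienophile under neutral conditions that cannot epimerise C‑11; the enone is used at once because such enones dimerise.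

Step 12
Reactants: 9 the silyloxydiene; 12 the exo‑methylene ketone
Product: 14 spiro adduct alcohol (new bonds C‑2–C‑4' and C‑14–C‑15'; C‑1=C‑10 alkene; 2‑hydroxy; C‑2 epimers), via silyl ether adduct 13 (not isolated)
Conditions: toluene, 70 °C; then HF·pyridine, THF, 0 °C to rt
Reagents that add atoms: none
Why: Thermal Diels–Alder reaction of the electron‑rich 1‑silyloxydiene with the s‑cis exo‑methylene ketone: the free terminus C‑14 bonds to the enone β‑carbon C‑15' and the silyloxy‑bearing C‑2 to the α‑carbon C‑4' (ortho rule), and the diene adds to the convex α face of the cis‑fused hydroazulenone, anti to its seven‑membered ring, which sets the spiro centre C‑4' with C‑2 α; both C‑2 epimers lead on, and fluoride removes the silyl group in the same flask.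

Step 13
Reactants: 14 the adduct alcohol
Product: 15 adduct enone (2‑oxo‑1(10)‑ene; spiro 1,3‑diketone with C‑3')
Conditions: DMP, CH2Cl2, rt
Reagents that add atoms: none
Why: Dess–Martin oxidation of the hindered allylic alcohol gives the tetrasubstituted enone and removes the C‑2 stereocentre; the carbon between the two ketones is quaternary, so the diketone cannot enolise there.

Step 14
Reactants: 15 the adduct enone
Product: 17 enol triflate (2‑triflyloxy‑1(2)‑ene, 10βH, C‑5 vinyl), via silyl enol ether 16 (not isolated)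
Conditions: Cu(OAc)2·H2O (5 mol %), (S)‑DTBM‑SEGPHOS (5 mol %), (EtO)2MeSiH, toluene, 0 °C; then CsF, PhNTf2, DME, rt
Reagents that add atoms: N‑phenylbis(trifluoromethanesulfonimide), O=S(=O)(N(c1ccccc1)S(=O)(=O)C(F)(F)F)C(F)(F)F; diethoxymethylsilane, CCO[SiH](C)OCC (its silicon is carried only by intermediate 16)
Why: Copper hydride‑catalysed conjugate hydrosilylation of the enone (isolated ketone, lactones and unactivated alkenes should be spared) delivers hydride to C‑10 and gives the silyl enol ether regiospecifically at C‑1=C‑2; the bulky chiral bisphosphine is meant to direct hydride to the β face (H‑10β, C‑14 α), the antipode being confirmed by trial, and fluoride‑induced O‑sulfonylation fixes the enolate as the enol triflate.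

Step 15
Reactants: 17 the enol triflate
Product: 18 CNP0240988.1
Conditions: Pd(PPh3)4 (10 mol %), CO (1 atm), i‑Pr2NEt, MeCN–toluene, 70 °C
Reagents that add atoms: carbon monoxide, [C-]#[O+]
Why: Oxidative addition of zerovalent palladium into the C‑2–OTf bond, CO insertion to the C‑3 acylpalladium, 5‑exo‑trig syn‑acylpalladation of the C‑5 vinyl group (C‑3–C‑4 bond) and syn β‑hydride elimination of H‑4 from the primary alkylpalladium at C‑15 give the ketone, the ring and the exo‑methylene in one operation. The closest known reaction type is the palladium‑catalysed carbonylative cyclisation (cyclic acylpalladation–dehydropalladation) of 1‑halo‑1,4‑dienes to 5‑methylenecyclopent‑2‑enones. The only ring closed is the cyclopentenone, by 5‑exo‑trig attack of the acyl carbon on the internal vinyl carbon C‑4. No lasting stereocentre is created: C‑4 is sp3 only in the alkylpalladium intermediate, and C‑5 and C‑10 are not touched. The step needs acylpalladation to outrun O‑acylation by the enol of the neighbouring cyclopentanone and direct reduction of the acylpalladium; the vinyl group held cis across the C‑1=C‑2 alkene three atoms from the acyl carbon, the absence of external nucleophiles and a hindered amine base should secure this. H‑4 is the only β‑hydrogen of the alkylpalladium, so the exo‑methylene is the only alkene that can form.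

**Compound list**

1 | dehydrocostus lactone, guaia‑4(15),10(14),11(13)‑trien‑12,6α‑olide (1αH,5αH,6βH,7αH) | C=C1CC[C@@H]2[C@@H]([C@@H]3[C@H]1CCC3=C)OC(=O)C2=C | starting material
2 | mokko lactone, (11S)‑guaia‑4(15),10(14)‑dien‑12,6α‑olide (11‑methyl α) | C=C1CC[C@@H]2[C@@H]([C@@H]3[C@H]1CCC3=C)OC(=O)[C@H]2C | intermediate
3 | (11S)‑3α‑hydroxyguaia‑4(15),10(14)‑dien‑12,6α‑olide | C=C1CC[C@@H]2[C@@H]([C@@H]3[C@H]1C[C@@H](O)C3=C)OC(=O)[C@H]2C | intermediate
4 | (11S)‑3‑oxoguaia‑4(15),10(14)‑dien‑12,6α‑olide | C=C1CC[C@@H]2[C@@H]([C@@H]3[C@H]1CC(=O)C3=C)OC(=O)[C@H]2C | intermediate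
5 | (11S)‑15‑(dimethylphenylsilyl)‑3‑oxoguai‑10(14)‑en‑12,6α‑olide, C‑4 epimers | C=C1CC[C@@H]2[C@@H]([C@@H]3[C@H]1CC(=O)C3C[Si](C)(C)c1ccccc1)OC(=O)[C@H]2C | intermediate
6 | (11S)‑15‑(dimethylphenylsilyl)‑2‑hydroxy‑3‑oxoguai‑10(14)‑en‑12,6α‑olide, C‑2 and C‑4 epimers | C=C1CC[C@@H]2[C@@H]([C@@H]3[C@H]1C(O)C(=O)C3C[Si](C)(C)c1ccccc1)OC(=O)[C@H]2C | intermediate
7 | (11S)‑15‑(dimethylphenylsilyl)‑2‑oxo‑2,3‑secoguai‑10(14)‑en‑12,6α‑olid‑3‑oic acid, C‑4 epimers (formyl on C‑1; CH(CO2H)CH2SiMe2Ph on C‑5) | C=C1CC[C@@H]2[C@@H]([C@@H](C(C[Si](C)(C)c3ccccc3)C(=O)O)[C@H]1C=O)OC(=O)[C@H]2C | intermediate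
8 | (11S)‑2‑oxo‑3‑nor‑2,3‑secoguaia‑4(15),10(14)‑dien‑12,6α‑olide (formyl on C‑1, 1αH; vinyl on C‑5, 5αH; exo‑methylene on C‑10) | C=C1CC[C@@H]2[C@@H]([C@@H](C=C)[C@H]1C=O)OC(=O)[C@H]2C | intermediate
9 | (1E,11S)‑2‑(tert‑butyldimethylsilyloxy)‑3‑nor‑2,3‑secoguaia‑1,4(15),10(14)‑trien‑12,6α‑olide | C=C1CC[C@@H]2[C@@H]([C@@H](C=C)/C1=C\O[Si](C)(C)C(C)(C)C)OC(=O)[C@H]2C | intermediate
10 | 11‑epi‑mokko lactone, (11R)‑guaia‑4(15),10(14)‑dien‑12,6α‑olide (11‑methyl β) | C=C1CC[C@@H]2[C@@H]([C@@H]3[C@H]1CCC3=C)OC(=O)[C@@H]2C | intermediate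
11 | (11R)‑3α‑hydroxyguaia‑4(15),10(14)‑dien‑12,6α‑olide | C=C1CC[C@@H]2[C@@H]([C@@H]3[C@H]1C[C@@H](O)C3=C)OC(=O)[C@@H]2C | intermediate
12 | (11R)‑3‑oxoguaia‑4(15),10(14)‑dien‑12,6α‑olide | C=C1CC[C@@H]2[C@@H]([C@@H]3[C@H]1CC(=O)C3=C)OC(=O)[C@@H]2C | intermediate
13 | Diels–Alder adduct silyl ether: 2‑(tert‑butyldimethylsilyloxy), bonds C‑2–C‑4' and C‑14–C‑15', C‑1=C‑10 alkene, C‑2 on the α face of C‑4', C‑2 epimers | CC(C)(C)[Si](C)(C)OC1C2=C(CC[C@@H]3[C@H](OC(=O)[C@H]3C)[C@H]2C=C)CC[C@]14C(=O)C[C@H]5C(=C)CC[C@@H]6[C@H](OC(=O)[C@@H]6C)[C@H]54 | intermediate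
14 | adduct alcohol: as 13 with free 2‑hydroxyl, C‑2 epimers | OC1C2=C(CC[C@@H]3[C@H](OC(=O)[C@H]3C)[C@H]2C=C)CC[C@]14C(=O)C[C@H]5C(=C)CC[C@@H]6[C@H](OC(=O)[C@@H]6C)[C@H]54 | intermediate
15 | adduct enone: 2‑oxo‑1(10)‑ene, spiro 1,3‑diketone with C‑3' | O=C1C2=C(CC[C@@H]3[C@H](OC(=O)[C@H]3C)[C@H]2C=C)CC[C@]14C(=O)C[C@H]5C(=C)CC[C@@H]6[C@H](OC(=O)[C@@H]6C)[C@H]54 | intermediate
16 | diethoxymethylsilyl enol ether of the 10βH ketone (C‑1=C‑2) | CCO[Si](C)(OCC)OC1=C2[C@@H](CC[C@@H]3[C@H](OC(=O)[C@H]3C)[C@H]2C=C)CC[C@]14C(=O)C[C@H]5C(=C)CC[C@@H]6[C@H](OC(=O)[C@@H]6C)[C@H]54 | intermediate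
17 | enol triflate: 2‑(trifluoromethanesulfonyloxy)‑1(2)‑ene, 10βH, vinyl on C‑5 | O=S(=O)(OC1=C2[C@@H](CC[C@@H]3[C@H](OC(=O)[C@H]3C)[C@H]2C=C)CC[C@]14C(=O)C[C@H]5C(=C)CC[C@@H]6[C@H](OC(=O)[C@@H]6C)[C@H]54)C(F)(F)F | intermediate
18 | CNP0240988.1 | C=C1C(=O)C2=C3[C@@H](CC[C@@H]4[C@H](OC(=O)[C@H]4C)[C@@H]13)CC[C@]21C(=O)C[C@H]2C(=C)CC[C@@H]3[C@H](OC(=O)[C@@H]3C)[C@H]21 | target

**Step count and risks**

Total step count: 15. Longest linear sequence: 12 steps (steps 1–8, then 12–15).

Three steps most likely to fail: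

1. Step 14. Hydride delivery to the tetrasubstituted β‑carbon C‑10 may be slow, so that reduction of the cyclopentanone carbonyl or delivery to the more open α face competes; in the fluoride stage, proton transfer from the cyclopentanone may scramble the enolate. Fallback: starting from 15, the hydrosilylation is run under substrate control with the achiral, ketone‑tolerant cluster [(Ph3P)CuH]6 and (EtO)2MeSiH, and the C‑10 epimer that then predominates is carried on. The 10‑epimeric silyl enol ether F1 is triflated (CsF, PhNTf2) to the 10‑epimeric enol triflate F2, which is carbonylated as in step 15 to 10‑epi‑18 F3. H‑10 is a γ‑hydrogen of the new cyclopentenone, so brief treatment with DBU in CH2Cl2 (vinylogous enolisation through the C‑3 dienolate, γ‑reprotonation) should equilibrate C‑10; whether the equilibrium favours 18 would have to be established. This rejoins the route at 18.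

2. Step 12. Periselectivity may be poor: the s‑cis enone can act as a heterodiene toward the silyl enol ether, the dienophile can dimerise, or the diene can hydrolyse. Fallback: from 9 and 12 a stepwise ionic annulation is used. Sc(OTf)3‑catalysed vinylogous Mukaiyama–Michael addition (C‑14 to C‑15', CH2Cl2, −78 °C) and acidic work‑up should give the keto enal F4. Intramolecular aldol addition of the cyclopentanone (DBU cat., THF, 0 °C; only the C‑4' enol can reach the aldehyde, attack from the α face) then closes the C‑2–C‑4' bond and returns to 14.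

3. Step 7. The anodic oxidation may be unselective: the aldehyde may be oxidised, or methanol may capture the cation before silicon is lost. Fallback: from 4, without silicon, conjugate reduction with [(Ph3P)CuH]6 (benzene, H2O) gives the 4‑methyl ketone F5. The same hydroxylation (LiHMDS, then the oxaziridine) gives the α‑ketol F6, and periodate cleavage gives the aldehyde acid F7. Photocatalytic dehydrogenative decarboxylation (9‑mesityl‑10‑methylacridinium tetrafluoroborate, Co(dmgH)2(py)Cl, blue light), in which the cobalt catalyst removes a hydrogen from the unhindered methyl group of the C‑4 radical, should give the vinyl compound and rejoin at 8.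

**Further compounds**

F1 | step 14 | 10‑epimer (10αH) of silyl enol ether 16 | CCO[Si](C)(OCC)OC1=C2[C@H](CC[C@@H]3[C@H](OC(=O)[C@H]3C)[C@H]2C=C)CC[C@]14C(=O)C[C@H]5C(=C)CC[C@@H]6[C@H](OC(=O)[C@@H]6C)[C@H]54
F2 | step 14 | 10‑epimer (10αH) of enol triflate 17 | O=S(=O)(OC1=C2[C@H](CC[C@@H]3[C@H](OC(=O)[C@H]3C)[C@H]2C=C)CC[C@]14C(=O)C[C@H]5C(=C)CC[C@@H]6[C@H](OC(=O)[C@@H]6C)[C@H]54)C(F)(F)F
F3 | step 14 | 10‑epi‑18 | C=C1C(=O)C2=C3[C@H](CC[C@@H]4[C@H](OC(=O)[C@H]4C)[C@@H]13)CC[C@]21C(=O)C[C@H]2C(=C)CC[C@@H]3[C@H](OC(=O)[C@@H]3C)[C@H]21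
F4 | step 12 | keto enal: Michael adduct with C‑14–C‑15' bond, 1(10)‑en‑2‑al, C‑4' epimers | O=CC1=C(CC[C@@H]2[C@H](OC(=O)[C@H]2C)[C@H]1C=C)CCC4C(=O)C[C@H]5C(=C)CC[C@@H]6[C@H](OC(=O)[C@@H]6C)[C@H]54
F5 | step 7 | (11S)‑3‑oxoguai‑10(14)‑en‑12,6α‑olide, C‑4 epimers | C=C1CC[C@@H]2[C@@H]([C@@H]3[C@H]1CC(=O)C3C)OC(=O)[C@H]2C
F6 | step 7 | (11S)‑2‑hydroxy‑3‑oxoguai‑10(14)‑en‑12,6α‑olide, C‑2 and C‑4 epimers | C=C1CC[C@@H]2[C@@H]([C@@H]3[C@H]1C(O)C(=O)C3C)OC(=O)[C@H]2C
F7 | step 7 | (11S)‑2‑oxo‑2,3‑secoguai‑10(14)‑en‑12,6α‑olid‑3‑oic acid, C‑4 epimers | C=C1CC[C@@H]2[C@@H]([C@@H](C(C)C(=O)O)[C@H]1C=O)OC(=O)[C@H]2C
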